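The synthesis rests on disconnecting the C6–O bond of the 6α-hydroxy C18 ester back to a free C18 acid. In the abietic acid-derived trans-decalin the equatorial carboxyl on C4 (ring A) lies peri and parallel to the equatorial C6–H of ring B. A manganese-catalysed, acid-directed C–H lactonisation should therefore install the C6 oxygen with its configuration and close a temporary γ-lactone in one operation. Its substrate is an ambreinolide-type tricycle: ring C of abietic acid is excised, and the C8 oxygen and C13 are tied together as a δ-lactone. This lactone protects the tertiary alcohol and later supplies the acyl carbon from which the hydroperoxy butenolide side chain is built.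

Key step: step 7

Remarks and assumptions (chemistry only)
- Numbering: abietane numbering for compounds 1–5; labdane-type numbering from 6 on (C17 = methyl on C8, C18 = carboxyl carbon on C4, C16 = methyl on C13, C14/C15 = side-chain alkene, butenolide atoms C2′ (C=O) to C5′ (carbinol)).
- Abbreviations: TES = triethylsilyl; TBS = tert-butyldimethylsilyl; pdp = N,N′-bis(pyridin-2-ylmethyl)-2,2′-bipyrrolidine; Me-CBS = 1-methyl-3,3-diphenyltetrahydro-1H,3H-pyrrolo[1,2-c][1,3,2]oxazaborole.
- Assumption 1: the (S)-binaphthoxide catalyst of step 11 is taken to give the (S)-2-alkyl-2-methyloxirane from a methyl ketone; if the sense is opposite, the (R)-catalyst is used.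
- Assumption 2: in step 19 the α-methyl-branched C4′ arm is taken as the larger group at the oxazaborolidine; Me-CBS of the sense that furnishes the (5′S)-alcohol is used.
- Assumption 3: the configuration of the transient 13,14-diol 3 is left open because both centres are cleaved in the same flask.

Step 1
Reactants: 1 abietic acid
Product: 2 benzyl abietate
Conditions: BnBr, K2CO3, DMF, rt
Reagents that add atoms: benzyl bromide BrCc1ccccc1
Why: SN2 O-alkylation of the carboxylate masks the hindered C18 acid as an ester that tolerates the oxidants ahead and is later removed by hydrogenolysis without base.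

Step 2
Reactants: 2 benzyl abietate
Product: 4 benzyl 13-oxo-13,14-secoabiet-7-en-14-al-18-oate, via cis-13,14-diol 3 (not isolated)
Conditions: OsO4 (2 mol %), NMO, acetone–H2O, rt; then NaIO4, rt
Reagents that add atoms: N-methylmorpholine N-oxide C[N+]1([O-])CCOCC1; water O
Why: Upjohn dihydroxylation should take the more exposed C13=C14 bond of the diene, and periodate glycol cleavage then opens ring C to the C13 isopropyl ketone and the C7=C8–C14 enal, whose alkene is deactivated toward further osmylation.

Step 3
Reactants: 4 benzyl 13-oxo-13,14-secoabiet-7-en-14-al-18-oate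
Product: 6 benzyl ester of the ring-C-opened 8(17)-methylene isopropyl ketone (C9 side chain CH2CH2COCH(CH3)2), via C14 tosylhydrazone 5 (not isolated)
Conditions: TsNHNH2, EtOH, rt; then catecholborane, CHCl3, 0 °C; NaOAc·3H2O, reflux
Reagents that add atoms: none
Why: Aldehyde-selective hydrazone formation and Kabalka reduction (hydride addition to C=N, loss of sulfinate, retro-ene loss of N2 from the allylic diazene) should deliver hydrogen to C7 and move the double bond to the exocyclic C8(17) position, the hindered isopropyl ketone reacting more slowly with both reagents.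

Step 4
Reactants: 6 benzyl ester of the 8(17)-methylene isopropyl ketone
Product: 7 benzyl ester of the 8α-hydroxy isopropyl ketone (8β-methyl)
Conditions: Co(acac)2 (20 mol %), PhSiH3, O2 (1 atm), THF, rt
Reagents that add atoms: dioxygen O=O
Why: Mukaiyama hydration (hydrogen-atom transfer to the methylene, capture of the tertiary C8 radical by O2) gives the Markovnikov alcohol, and O2 should approach from the α face because the axial β face is shielded by the C10 methyl, which sets the 8α-OH/8β-methyl centre.

Step 5
Reactants: 7 benzyl ester of the 8α-hydroxy isopropyl ketone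
Product: 9 benzyl 13-oxo-8α,13-epoxy-14,15,16-trinorlabdan-18-oate (δ-lactone), via isopropyl ester 8 (not isolated)
Conditions: mCPBA, NaHCO3, CH2Cl2, rt; then KOtBu (20 mol %), THF, 0 °C to rt
Reagents that add atoms: 3-chloroperbenzoic acid OOC(=O)c1cccc(Cl)c1
Why: Baeyer–Villiger oxidation with migration of the secondary isopropyl group turns C13 into an ester carbonyl, and alkoxide-catalysed transesterification by the C8 tertiary alkoxide (6-exo-trig, Thorpe–Ingold assisted) closes the δ-lactone under conditions that cannot dehydrate the tertiary alcohol.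

Step 6
Reactants: 9 benzyl ester δ-lactone
Product: 10 13-oxo-8α,13-epoxy-14,15,16-trinorlabdan-18-oic acid (C18 acid with the 8,13-δ-lactone)
Conditions: H2 (1 atm), Pd/C, EtOAc, rt
Reagents that add atoms: none
Why: Hydrogenolysis of the benzyl ester frees the C18 acid under neutral conditions that leave the δ-lactone untouched.

Step 7
Reactants: 10 C18 acid with the 8,13-δ-lactone
Product: 11 18,6α-γ-lactone 8α,13-δ-lactone (bis-lactone)
Conditions: Mn(OTf)2(pdp) (3 mol %, matched enantiomer), H2O2 (50 % aq., 1.5 equiv, slow addition), (CF3)2CHOH, 0 °C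
Reagents that add atoms: none
Why: The C18 acid binds the divalent manganese catalyst and helps to split the coordinated H2O2 heterolytically to a pentavalent manganese-oxo carboxylate, which abstracts the equatorial C6 α hydrogen inside the chelate; the C6 radical is then captured by the bound carboxylate oxygen (rebound), so the ring oxygen is the acid's own. The closest known reaction type is the carboxylic-acid-directed γ-C–H lactonisation of unactivated methylene groups with manganese aminopyridine catalysts and H2O2. The γ-lactone (C18, C4, C5, C6, O) is closed by C6–O bond formation, a five-membered closure across the peri positions that is trans-fused to ring B. The new stereocentre C6 is substrate-controlled: the tethered carboxylate reaches only the α hydrogen and returns oxygen to that face before the radical can invert, giving the 6α oxygen. The step needs C6 to win over the other γ methylene (C2) and over the tertiary C–H bonds; the equatorial C18 carboxyl is in syn-pentane-like contact with C6–Hα but anti to the C3–C2 bond, and the δ-lactone masks the C8 oxygen and inductively deactivates C7, C9, C11 and C12.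

Step 8
Reactants: 11 bis-lactone
Product: 13 dimethyl 6α,8α-dihydroxy-14,15,16-trinorlabdane-13,18-dioate, via dipotassium dicarboxylate 12 (not isolated)
Conditions: KOH, MeOH–H2O, 70 °C; evaporate; MeI, DMF, rt
Reagents that add atoms: potassium hydroxide [K+].[OH-]; iodomethane CI
Why: Saponification opens both lactones irreversibly, and SN2 O-methylation of the two carboxylates without acidification (so neither hydroxy acid can re-close) gives the C18 methyl ester of the target and a reactive C13 methyl ester.

Step 9
Reactants: 13 dimethyl 6α,8α-dihydroxy diester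
Product: 14 dimethyl 6α,8α-bis(triethylsilyloxy)-14,15,16-trinorlabdane-13,18-dioate
Conditions: TESOTf, 2,6-lutidine, CH2Cl2, −78 to 0 °C
Reagents that add atoms: triethylsilyl trifluoromethanesulfonate CC[Si](CC)(CC)OS(=O)(=O)C(F)(F)F
Why: Silylation with a silyl triflate protects the peri-hindered C6 secondary and the C8 tertiary hydroxyl, so later alkoxides cannot re-lactonise onto C18 or C13 and the C8 oxygen is a poorer neighbouring nucleophile toward C13.

Step 10
Reactants: 14 bis(triethylsilyl) diester
Product: 16 methyl 13-oxo-6α,8α-bis(triethylsilyloxy)-14,15-dinorlabdan-18-oate (C13 methyl ketone), via Weinreb amide 15 (not isolated)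
Conditions: MeNH(OMe)·HCl, iPrMgCl, THF, −20 °C; then MeMgBr, 0 °C
Reagents that add atoms: methylmagnesium bromide C[Mg]Br
Why: Magnesium-amide aminolysis converts only the unhindered C13 ester (the C18 ester sits on a quaternary carbon next to the C6 silyl ether) into the Weinreb amide, whose chelated tetrahedral intermediate limits Grignard addition to one methyl group.

Step 11
Reactants: 16 C13 methyl ketone
Product: 17 methyl (13S)-13,14-epoxy-6α,8α-bis(triethylsilyloxy)-15-norlabdan-18-oate
Conditions: Me3S(O)I, NaH; LaLi3((S)-binaphthoxide)3 (10 mol %), (2,4,6-(MeO)3C6H2)3P=O (10 mol %), 5 Å MS, THF, rt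
Reagents that add atoms: dimethylsulfoxonium methylide (made in the flask from trimethylsulfoxonium iodide) C[S+](C)(=O)[CH2-]
Why: In this catalytic asymmetric Corey–Chaykovsky epoxidation the lanthanum–lithium binaphthoxide activates ketone and ylide together and should direct methylene transfer to one face of the methyl ketone, setting C13 as the (S)-oxirane by reagent control because the ring stereocentres are too remote to interfere.

Step 12
Reactants: 17 (13S)-epoxide
Product: 18 methyl (13R)-13-hydroperoxy-14-hydroxy-6α,8α-bis(triethylsilyloxy)-15-norlabdan-18-oate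
Conditions: H2O2 (anhydrous, in Et2O, excess), H3PMo12O40 (5 mol %), Et2O, rt
Reagents that add atoms: hydrogen peroxide OO
Why: In this acid-catalysed perhydrolysis of a 2,2-dialkyl oxirane H2O2 attacks the tertiary C13 of the activated epoxide from the rear (borderline SN2, inversion), which turns the (S)-epoxide into the (13R) tertiary hydroperoxide and frees C14 as a primary alcohol.

Step 13
Reactants: 18 hydroxy hydroperoxide
Product: 19 methyl (13R)-13-(tert-butyldimethylsilylperoxy)-14-hydroxy-6α,8α-bis(triethylsilyloxy)-15-norlabdan-18-oate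
Conditions: TBSCl (1.1 equiv), imidazole, DMF, −20 °C
Reagents that add atoms: tert-butyldimethylsilyl chloride CC(C)(C)[Si](C)(C)Cl
Why: This O-silylation should be chemoselective because the hydroperoxide OH is several pKa units more acidic and less encumbered than the neopentyl C14 hydroxyl, and the silyl peroxide it gives blocks trioxane formation and O–O cleavage in the next steps.

Step 14
Reactants: 19 silyl peroxide alcohol
Product: 20 methyl (13R)-13-(tert-butyldimethylsilylperoxy)-14-oxo-6α,8α-bis(triethylsilyloxy)-15-norlabdan-18-oate (α-silylperoxy aldehyde)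
Conditions: Dess–Martin periodinane, NaHCO3, CH2Cl2, 0 °C to rt
Reagents that add atoms: none
Why: Dess–Martin oxidation of the primary alcohol under buffered conditions gives the aldehyde, which has no α-hydrogen and so cannot epimerise or undergo Kornblum–DeLaMare cleavage.

Step 15
Reactants: 21 methyl (Z)-3-iodobut-2-enoate; 22 tributyl(1-ethoxyvinyl)stannane
Product: 23 methyl (2Z)-4-ethoxy-3-methylpenta-2,4-dienoate
Conditions: PdCl2(PPh3)2 (5 mol %), CuI (10 mol %), DMF, 60 °C
Reagents that add atoms: none
Why: Stille coupling of the β-iodo enoate with an acetyl-anion equivalent proceeds with retention of the Z geometry that the later lactonisation needs.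

Step 16
Reactants: 23 methyl (2Z)-4-ethoxy-3-methylpenta-2,4-dienoate
Product: 24 methyl (2Z)-5-iodo-3-methyl-4-oxopent-2-enoate
Conditions: NIS, THF–H2O, 0 °C
Reagents that add atoms: N-iodosuccinimide O=C1CCC(=O)N1I; water O
Why: Electrophilic iodination of the enol ether at its terminal carbon and hydrolysis of the oxocarbenium ion give the iodomethyl ketone, the electron-poor enoate being unreactive toward the iodonium source.

Step 17
Reactants: 24 methyl (2Z)-5-iodo-3-methyl-4-oxopent-2-enoate
Product: 25 methyl (2Z)-5-(dimethoxyphosphoryl)-3-methyl-4-oxopent-2-enoate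
Conditions: P(OMe)3, toluene, 50 °C
Reagents that add atoms: trimethyl phosphite COP(OC)OC
Why: In this Michaelis–Arbuzov reaction SN2 attack at the carbon of an α-iodo ketone outruns the Perkow pathway and gives the β-ketophosphonate.

Step 18
Reactants: 20 α-silylperoxy aldehyde; 25 β-ketophosphonate
Product: 26 protected (13R,14E,3′Z)-dienone: C13(OOTBS)(CH3)–CH=CH–C(=O)–C(CH3)=CH–CO2Me on the bis(triethylsilyl) decalin
Conditions: LiCl, iPr2NEt, MeCN, rt
Reagents that add atoms: none
Why: Horner–Wadsworth–Emmons olefination under Masamune–Roush conditions adds the stabilised phosphonate anion to the α-quaternary aldehyde and the reversible addition funnels to the E enone (C14=C15), the weak amine base sparing the silyl peroxide and the Z enoate.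

Step 19
Reactants: 26 protected dienone
Product: 28 6,8-bis(triethylsilyl) ether and tert-butyldimethylsilyl peroxide of the target, via hydroxy ester 27 (not isolated)
Conditions: Me-CBS (0.5 equiv, the enantiomer that delivers 27), catecholborane, toluene, −78 °C; MeOH; PPTS (cat.), CH2Cl2, rt
Reagents that add atoms: none
Why: In this Corey–Bakshi–Shibata reduction the oxazaborolidine should bind the ketone anti to the larger α-methyl-branched C4′ arm and deliver hydride 1,2 to one face, setting C5′ as (S) by reagent control, and the resulting Z γ-hydroxy enoate lactonises (5-exo-trig) to the butenolide.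

Step 20
Reactants: 28 silyl-protected target
Product: 29 CNP0128148.1 (target)
Conditions: HF·pyridine, pyridine, THF, 0 °C to rt
Reagents that add atoms: none
Why: Fluoride-mediated desilylation cleaves the silyl peroxide and both triethylsilyl ethers under buffered conditions that should leave the tertiary allylic hydroperoxide, the butenolide and the 6-hydroxy ester intact.

Compound list
1 | abietic acid (abieta-7,13-dien-18-oic acid) | OC(=O)[C@]1(C)CCC[C@@]2(C)[C@H]1CC=C3C=C(C(C)C)CC[C@H]23 | starting material
2 | benzyl abietate | O=C(OCc1ccccc1)[C@]1(C)CCC[C@@]2(C)[C@H]1CC=C3C=C(C(C)C)CC[C@H]23 | intermediate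
3 | benzyl 13,14-dihydroxyabiet-7-en-18-oate (cis-diol, C13/C14 configuration not assigned) | O=C(OCc1ccccc1)[C@]1(C)CCC[C@@]2(C)[C@H]1CC=C3C(O)C(O)(C(C)C)CC[C@H]23 | intermediate (not isolated)
4 | benzyl 13-oxo-13,14-secoabiet-7-en-14-al-18-oate (keto enal) | O=C(OCc1ccccc1)[C@]1(C)CCC[C@@]2(C)[C@H]1CC=C(C=O)[C@@H]2CCC(=O)C(C)C | intermediate
5 | C14 (E)-tosylhydrazone of 4 | O=C(OCc1ccccc1)[C@]1(C)CCC[C@@]2(C)[C@H]1CC=C(/C=N/NS(=O)(=O)c3ccc(C)cc3)[C@@H]2CCC(=O)C(C)C | intermediate (not isolated)
6 | benzyl ester of the 8(17)-methylene isopropyl ketone | O=C(OCc1ccccc1)[C@]1(C)CCC[C@@]2(C)[C@H]1CCC(=C)[C@@H]2CCC(=O)C(C)C | intermediate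
7 | benzyl ester of the 8α-hydroxy-8β-methyl isopropyl ketone | O=C(OCc1ccccc1)[C@]1(C)CCC[C@@]2(C)[C@H]1CC[C@@](C)(O)[C@@H]2CCC(=O)C(C)C | intermediate
8 | benzyl 18-ester, isopropyl 13-ester of the 8α-hydroxy-14,15,16-trinorlabdane-13,18-dioic acid | O=C(OCc1ccccc1)[C@]1(C)CCC[C@@]2(C)[C@H]1CC[C@@](C)(O)[C@@H]2CCC(=O)OC(C)C | intermediate (not isolated)
9 | benzyl 13-oxo-8α,13-epoxy-14,15,16-trinorlabdan-18-oate (δ-lactone) | O=C(OCc1ccccc1)[C@]1(C)CCC[C@@]2(C)[C@H]1CC[C@@](C)(O3)[C@@H]2CCC3=O | intermediate
10 | 13-oxo-8α,13-epoxy-14,15,16-trinorlabdan-18-oic acid (key-step precursor) | OC(=O)[C@]1(C)CCC[C@@]2(C)[C@H]1CC[C@@](C)(O3)[C@@H]2CCC3=O | intermediate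
11 | 18,6α-γ-lactone 8α,13-δ-lactone (key-step product) | O=C4[C@]1(C)CCC[C@@]2(C)[C@H]1[C@@H](O4)C[C@@](C)(O3)[C@@H]2CCC3=O | intermediate
12 | dipotassium 6α,8α-dihydroxy-14,15,16-trinorlabdane-13,18-dioate | [K+].[K+].[O-]C(=O)[C@]1(C)CCC[C@@]2(C)[C@H]1[C@@H](O)C[C@@](C)(O)[C@@H]2CCC([O-])=O | intermediate (not isolated)
13 | dimethyl 6α,8α-dihydroxy-14,15,16-trinorlabdane-13,18-dioate | COC(=O)[C@]1(C)CCC[C@@]2(C)[C@H]1[C@@H](O)C[C@@](C)(O)[C@@H]2CCC(=O)OC | intermediate
14 | dimethyl 6α,8α-bis(triethylsilyloxy)-14,15,16-trinorlabdane-13,18-dioate | COC(=O)[C@]1(C)CCC[C@@]2(C)[C@H]1[C@@H](O[Si](CC)(CC)CC)C[C@@](C)(O[Si](CC)(CC)CC)[C@@H]2CCC(=O)OC | intermediate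
15 | C13 N-methoxy-N-methylamide of 14 | COC(=O)[C@]1(C)CCC[C@@]2(C)[C@H]1[C@@H](O[Si](CC)(CC)CC)C[C@@](C)(O[Si](CC)(CC)CC)[C@@H]2CCC(=O)N(C)OC | intermediate (not isolated)
16 | methyl 13-oxo-6α,8α-bis(triethylsilyloxy)-14,15-dinorlabdan-18-oate | COC(=O)[C@]1(C)CCC[C@@]2(C)[C@H]1[C@@H](O[Si](CC)(CC)CC)C[C@@](C)(O[Si](CC)(CC)CC)[C@@H]2CCC(C)=O | intermediate
17 | methyl (13S)-13,14-epoxy-6α,8α-bis(triethylsilyloxy)-15-norlabdan-18-oate | COC(=O)[C@]1(C)CCC[C@@]2(C)[C@H]1[C@@H](O[Si](CC)(CC)CC)C[C@@](C)(O[Si](CC)(CC)CC)[C@@H]2CC[C@@]1(C)CO1 | intermediate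
18 | methyl (13R)-13-hydroperoxy-14-hydroxy-6α,8α-bis(triethylsilyloxy)-15-norlabdan-18-oate | COC(=O)[C@]1(C)CCC[C@@]2(C)[C@H]1[C@@H](O[Si](CC)(CC)CC)C[C@@](C)(O[Si](CC)(CC)CC)[C@@H]2CC[C@](C)(CO)OO | intermediate
19 | methyl (13R)-13-(tert-butyldimethylsilylperoxy)-14-hydroxy-6α,8α-bis(triethylsilyloxy)-15-norlabdan-18-oate | COC(=O)[C@]1(C)CCC[C@@]2(C)[C@H]1[C@@H](O[Si](CC)(CC)CC)C[C@@](C)(O[Si](CC)(CC)CC)[C@@H]2CC[C@](C)(CO)OO[Si](C)(C)C(C)(C)C | intermediate
20 | methyl (13R)-13-(tert-butyldimethylsilylperoxy)-14-oxo-6α,8α-bis(triethylsilyloxy)-15-norlabdan-18-oate | COC(=O)[C@]1(C)CCC[C@@]2(C)[C@H]1[C@@H](O[Si](CC)(CC)CC)C[C@@](C)(O[Si](CC)(CC)CC)[C@@H]2CC[C@](C)(C=O)OO[Si](C)(C)C(C)(C)C | intermediate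
21 | methyl (Z)-3-iodobut-2-enoate | COC(=O)/C=C(/C)I | starting material
22 | tributyl(1-ethoxyvinyl)stannane | CCCC[Sn](CCCC)(CCCC)C(=C)OCC | starting material
23 | methyl (2Z)-4-ethoxy-3-methylpenta-2,4-dienoate | COC(=O)/C=C(/C)C(=C)OCC | intermediate
24 | methyl (2Z)-5-iodo-3-methyl-4-oxopent-2-enoate | COC(=O)/C=C(/C)C(=O)CI | intermediate
25 | methyl (2Z)-5-(dimethoxyphosphoryl)-3-methyl-4-oxopent-2-enoate | COC(=O)/C=C(/C)C(=O)CP(=O)(OC)OC | intermediate
26 | protected (13R,14E,3′Z)-dienone | COC(=O)[C@]1(C)CCC[C@@]2(C)[C@H]1[C@@H](O[Si](CC)(CC)CC)C[C@@](C)(O[Si](CC)(CC)CC)[C@@H]2CC[C@](C)(/C=C/C(=O)C(/C)=C\C(=O)OC)OO[Si](C)(C)C(C)(C)C | intermediate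
27 | protected (13R,14E,5′S,3′Z)-γ-hydroxy enoate | COC(=O)[C@]1(C)CCC[C@@]2(C)[C@H]1[C@@H](O[Si](CC)(CC)CC)C[C@@](C)(O[Si](CC)(CC)CC)[C@@H]2CC[C@](C)(/C=C/[C@H](O)C(/C)=C\C(=O)OC)OO[Si](C)(C)C(C)(C)C | intermediate (not isolated)
28 | 6,8-bis(triethylsilyl) ether, 13-(tert-butyldimethylsilyl) peroxide of the target | COC(=O)[C@]1(C)CCC[C@@]2(C)[C@H]1[C@@H](O[Si](CC)(CC)CC)C[C@@](C)(O[Si](CC)(CC)CC)[C@@H]2CC[C@](C)(/C=C/[C@@H]1OC(=O)C=C1C)OO[Si](C)(C)C(C)(C)C | intermediate
29 | CNP0128148.1: methyl (13R,14E)-13-hydroperoxy-6α,8α-dihydroxy-15-[(2S)-3-methyl-5-oxo-2,5-dihydrofuran-2-yl]labd-14-en-18-oate | COC(=O)[C@]1(C)CCC[C@@]2(C)[C@H]1[C@@H](O)C[C@@](C)(O)[C@@H]2CC[C@](C)(/C=C/[C@@H]1OC(=O)C=C1C)OO | target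

Total step count: 20 (17 on the main line, 3 for phosphonate 25).
Longest linear sequence: 17 steps (steps 1–14 and 18–20).

Steps most likely to fail

Step 7 (C–H lactonisation). What may go wrong: hydrogen abstraction at competing sites (the C2 methylene, tertiary C–H bonds, positions next to the lactone oxygen), over-oxidation, or stalling through catalyst deactivation before the acid is consumed. Fallback: setting out from 10, the acid is converted through its acid chloride ((COCl)2, cat. DMF; then NH3) into the primary carboxamide F1. Treating F1 with PhI(OAc)2 and I2 under visible light gives an N-iodoamide whose amidyl radical reaches the same peri C6–Hα by 1,5-hydrogen transfer. Iodination at C6 and O-cyclisation give the 18,6α-iminolactone F2, which is hydrolysed with dilute aqueous acid and so returns to the route at 11.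

Step 12 (perhydrolysis of the epoxide). What may go wrong: ionisation of the activated epoxide to a free tertiary cation, with erosion of configuration at C13 or capture by the C8 silyl ether oxygen, and loss of silyl groups under the acid. Fallback: setting out from 16, Wittig reaction with (methoxymethylene)triphenylphosphorane gives the methyl enol ether F3. Brief mild acid hydrolysis gives the α-methyl aldehyde F4, and TBSOTf/Et3N converts it into the tert-butyldimethylsilyl enol ether F5. Photooxygenation of F5 (O2, tetraphenylporphyrin, light, CH2Cl2, −78 °C) is an ene reaction of singlet oxygen with migration of silicon from the enol oxygen to the peroxide. It gives the α-silylperoxy aldehyde directly and returns to the route at 20. Stereocontrol at C13 is given up in this fallback: the C13 epimer F6 forms alongside and has to be removed by chromatography of the diastereomers, here or at 28.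

Step 19 (ketone reduction and lactonisation). What may go wrong: poor facial discrimination because both arms of the ketone are alkenyl groups, or Z-to-E isomerisation of the keto enoate before reduction so that the hydroxy ester cannot close. Fallback: C5′ is brought in with a fragment. Setting out from 20, Wittig methylenation (methylenetriphenylphosphorane, THF, −78 °C) gives the vinyl peroxide F7. Separately, ProPhenol/ZnMe2-mediated asymmetric addition of methyl propiolate to acrolein gives methyl (S)-4-hydroxyhex-5-en-2-ynoate F8, and syn addition of Me2CuLi followed by acid-induced lactonisation gives (S)-4-methyl-5-vinylfuran-2(5H)-one F9. Cross-metathesis of F7 with an excess of F9 (second-generation Hoveyda–Grubbs catalyst RuCl2(H2IMes)(=CH-C6H4-2-OiPr), CH2Cl2, 40 °C) should give the E alkene and returns to the route at 28.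

Further compounds
F1 | step 7 | 13-oxo-8α,13-epoxy-14,15,16-trinorlabdan-18-amide (primary amide of 10) | NC(=O)[C@]1(C)CCC[C@@]2(C)[C@H]1CC[C@@](C)(O3)[C@@H]2CCC3=O
F2 | step 7 | 18,6α-iminolactone of the 8α,13-δ-lactone | N=C4[C@]1(C)CCC[C@@]2(C)[C@H]1[C@@H](O4)C[C@@](C)(O3)[C@@H]2CCC3=O
F3 | step 12 | methyl 14-methoxy-6α,8α-bis(triethylsilyloxy)-15-norlabd-13-en-18-oate (E/Z mixture) | COC(=O)[C@]1(C)CCC[C@@]2(C)[C@H]1[C@@H](O[Si](CC)(CC)CC)C[C@@](C)(O[Si](CC)(CC)CC)[C@@H]2CCC(C)=COC
F4 | step 12 | methyl 14-oxo-6α,8α-bis(triethylsilyloxy)-15-norlabdan-18-oate (both C13 epimers) | COC(=O)[C@]1(C)CCC[C@@]2(C)[C@H]1[C@@H](O[Si](CC)(CC)CC)C[C@@](C)(O[Si](CC)(CC)CC)[C@@H]2CCC(C)C=O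
F5 | step 12 | methyl 14-(tert-butyldimethylsilyloxy)-6α,8α-bis(triethylsilyloxy)-15-norlabd-13-en-18-oate (E/Z mixture) | COC(=O)[C@]1(C)CCC[C@@]2(C)[C@H]1[C@@H](O[Si](CC)(CC)CC)C[C@@](C)(O[Si](CC)(CC)CC)[C@@H]2CCC(C)=CO[Si](C)(C)C(C)(C)C
F6 | step 12 | (13S) epimer of 20 | COC(=O)[C@]1(C)CCC[C@@]2(C)[C@H]1[C@@H](O[Si](CC)(CC)CC)C[C@@](C)(O[Si](CC)(CC)CC)[C@@H]2CC[C@@](C)(C=O)OO[Si](C)(C)C(C)(C)C
F7 | step 19 | methyl (13R)-13-(tert-butyldimethylsilylperoxy)-6α,8α-bis(triethylsilyloxy)labd-14-en-18-oate (vinyl peroxide) | COC(=O)[C@]1(C)CCC[C@@]2(C)[C@H]1[C@@H](O[Si](CC)(CC)CC)C[C@@](C)(O[Si](CC)(CC)CC)[C@@H]2CC[C@](C)(C=C)OO[Si](C)(C)C(C)(C)C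
F8 | step 19 | methyl (S)-4-hydroxyhex-5-en-2-ynoate | C=C[C@H](O)C#CC(=O)OC
F9 | step 19 | (S)-4-methyl-5-vinylfuran-2(5H)-one | C=C[C@@H]1OC(=O)C=C1C
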